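**Remark on numbering.** The chromanone half keeps flavonoid locants (O1, C2, C3, C4, C4a, C5–C8, C8a). The flavan half is primed (O1', C2', C3', C4', C4a', C5'–C8', C8a'). The aryl group on C2 is double-primed and the aryl group on C2' is triple-primed. CIP analysis of the target gives (2S,3S,2'R).

## The problem

The target is a 5,7-dihydroxychroman-4-one (rings A and C) whose C2 is a ketal carbon carrying O1, a 4-hydroxyphenyl group and O7' of a (2'R)-flavan. C3, the CH between the C4 ketone and C2, is bonded to C8' of the same flavan arene, so O7'–C2–C3–C8' closes a dihydrofuran that is cis-fused to ring C. There are three stereocentres but only two independent elements: the five-membered ring forces the C2 aryl group and the C3 hydrogen to be cis, so fixing C2 fixes C3. C2' lies four bonds from C3 across a flat arene and can neither direct the ketal nor be directed by it, so the C2/C3 pair must be set by a reagent. The ketal is the fragile part. C3–H is α to the ketone and β to two aryloxy leaving groups, so base (enolisation, β-elimination) or acid (ionisation at the benzylic, doubly oxygenated C2) should open it to an aromatic 3-aroyl-2-arylbenzofuran or a 3-arylflavone and erase both centres. It is therefore expected to be the high-energy isomer of its family and must be made late, irreversibly and near neutrality. The flavan adds a 4-oxygenated benzylic ether at C2' (acid, SN1 racemisation), a C4' methylene para to O7' (quinone methide on oxidation) and a phloroglucinol-type ring with two open sites, C6' and C8'. The handle for the key step is the C3–C8' bond: a 3-arylchromanone is an isoflavonoid. C8', flanked by O7' and O1', is a poor cross-coupling site but an excellent migrating group, so the bond can be made by shifting the flavan arene from the future C2 to C3 of a chalcone built on a C8' aldehyde.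

## Retrosynthesis

**24 to 23.** The five O–benzyl bonds are cut last. Hydrogenolysis is the one global deprotection that is neutral, which the ketal requires; acid- or fluoride/base-labile groups would put the final step at risk. The forward reaction must leave the tertiary benzylic ketal C–O bonds and the C2'–O1' ether untouched.

**23 to 21 and 22.** The C2–C1'' bond is cut. This is the only disconnection at C2 that forms an irreversible C–C bond on a precursor already holding both C–O bonds; the neighbouring cuts (C2–O7' onto a 3-arylflavone, C2–O1 onto a 3-aroylbenzofuran) are reversible heteroatom additions that run uphill against a chromone or a furan. Coumaronochromone 21 is much simpler: a flat, fully aromatic core with one stereocentre, stable to acid and base. The forward step asks a chiral arylpalladium catalyst to add the aryl group of 22 to one face of a tetrasubstituted, doubly oxygenated enone. This is without precedent and is the main risk of the plan.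

**21 to 18, 16 and 15.** The C2–O7' bond (and the O5' benzyl ether) is cut. Closure by addition–elimination of the O7' phenoxide on 2-iodochromone 18 is preferred to the dehydrogenative closure of a 2'-hydroxyisoflavone, because a quinone-type oxidant would meet a 7'-hydroxyflavan whose C4' methylene is para to the phenol. The iodide comes from zincation of C2–H in 16, the most acidic C–H of a chromone. The two phenols of 15 are silylated for that step, and the same silyl ethers later serve as the fluoride trigger for ring closure.

**15 to 13 (key step).** C3–C8' and C2–O1 are cut together, which takes the isoflavone back to 2'-hydroxychalcone 13. A cross-coupling at C8' would need a 2,6-dioxygenated arylmetal prone to protodemetalation next to two ortho substituents. The rearrangement instead uses the electron richness of that ring as migratory aptitude. The forward step needs aryl migration to beat methoxylation and arene oxidation, and closure through the ring A hydroxyl.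

**13 to 10 and 12.** The enone C=C is cut by aldol condensation, the convergent union of the two halves. Ketone 12 is one step from 11. The aldehyde is hindered and electron-rich, so the condensation needs strong base and time but has no competing enolisation.

**10 to 8 and 7.** The C8'–CHO bond is cut to bromide 8 and then to flavan 7. Bromination must choose C8' (between O1' and one alkoxy group) over C6' (between two alkoxy groups).

**7 to 6, 5, 4, 2 and 3; 2 to 1.** O1'–C2' is cut by an invertive Mitsunobu closure of (S)-carbinol 6. The carbinol comes from ketone 5 by asymmetric transfer hydrogenation, 5 from enone 4, and 4 from aldehyde 2 and ketone 3. MOM ethers are chosen for O5' and O7' because they survive hydroxide, organolithium and hydride chemistry, differ from the benzyl ethers elsewhere, and leave in the acid finish of the key step.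

## Roads not taken

**Alternative 1: benzannulation builds the flavan arene.** The cut removes C4a'–C8a', C5'–C6' and C8'–C8a'. In the forward sense, irradiation of furyl diazoketone A2 gives a furylketene by Wolff rearrangement, which combines with siloxyalkyne A3 ([2+2], four-electron opening, six-electron closure: Danheiser benzannulation) to give benzofuran A1.
- Merits: high convergence, and complete regiocontrol on the central arene. This is better than the chosen plan, which relies on a C8'/C6' preference in a bromination. The flavan ring would close by the same Mitsunobu logic.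
- Weak points: A2 and A3 each need several steps and a photochemical step on a heavily benzylated substrate. Above all, A1 is the aromatic 3-aroyl-2-arylbenzofuran. The ketal would have to be reached by adding one ring A hydroxyl to furan C2, a reversible dearomatising addition with no evident source of absolute control at C2/C3, after selective unmasking of one of three identical benzyl ethers.
- Against this the chosen plan sets a C–C bond formation driven by the boronic acid, on a substrate where both C–O bonds are already in place.

**Alternative 2: carbonylative three-component assembly.** The cut removes C2–O7', C3–C4 and C4–C4a. Alkynylphenol A5, aryl iodide A6 and carbon monoxide A7 would combine under zerovalent palladium catalysis (aroylpalladium-triggered attack of the phenol on the alkyne, reductive elimination) to give hexabenzyl benzofuran A4.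
- Merits: probably the shortest route to the full carbon skeleton; the reaction type is established for ortho-alkynylphenols; A5 could come from bromide 8 of the present route by alkynylation. In step count to the skeleton it beats the chosen plan.
- Weak points: A6 is a di-ortho-substituted, electron-rich iodide, so oxidative addition and CO insertion are slow and non-carbonylative coupling competes. The product is again the benzofuran, so the uphill, stereochemically uncontrolled ketal closure of Alternative 1 remains.
- The chosen plan spends more steps but arrives at the ketal-forming step with the right ring-chain connectivity.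

**Alternative 3: quinone methide cycloaddition closes the flavan ring last.** The cut removes C3'–C4' and O1'–C2'. A chiral phosphoric acid would dehydrate ortho-hydroxybenzyl alcohol A9 to an ortho-quinone methide that adds 4-vinylphenol A10, giving A8.
- Merits: C2' is set last under catalyst control and never has to survive acid, base or oxidant. That is a real advantage over the chosen plan, where the C2' ether is carried through eleven steps.
- Weak points: it presupposes the ketal core, so the C2/C3 problem is moved, not solved. The labile ketal must then survive a Brønsted acid whose job is to ionise a benzylic alcohol. The catalyst must also control C2' against two existing remote centres.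
- The chosen plan sets C2' early by a reliable transfer hydrogenation and keeps the ketal out of every acidic step.

Key step: step 10

## Route

Step 1
Reactants: 1 2,4,6-trihydroxybenzaldehyde
Product: 2 2-hydroxy-4,6-bis(methoxymethoxy)benzaldehyde
Conditions: MOMCl (2.2 equiv), i-Pr2NEt, CH2Cl2, 0 °C to rt
Reagents that add atoms: chloromethyl methyl ether, COCCl
Why: O-alkylation under amine base takes the two free hydroxyls; the hydroxyl hydrogen-bonded to the formyl group is left, as is usual for 2,4,6-trihydroxyaryl carbonyl compounds.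

Step 2
Reactants: 2 2-hydroxy-4,6-bis(methoxymethoxy)benzaldehyde; 3 1-[4-(benzyloxy)phenyl]ethanone
Product: 4 (E)-1-[4-(benzyloxy)phenyl]-3-[2-hydroxy-4,6-bis(methoxymethoxy)phenyl]prop-2-en-1-one
Conditions: KOH, EtOH, rt; AcOH work-up
Reagents that add atoms: none
Why: Claisen–Schmidt condensation of a methyl ketone enolate with a non-enolisable aldehyde, E1cB dehydration giving the (E)-enone; MOM and benzyl ethers are inert to hydroxide and the mild acid work-up avoids flavylium formation.

Step 3
Reactants: 4 (E)-1-[4-(benzyloxy)phenyl]-3-[2-hydroxy-4,6-bis(methoxymethoxy)phenyl]prop-2-en-1-one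
Product: 5 1-[4-(benzyloxy)phenyl]-3-[2-hydroxy-4,6-bis(methoxymethoxy)phenyl]propan-1-one
Conditions: H2 (1 atm), Pd/C, Ph2S, EtOAc, rt
Reagents that add atoms: none
Why: Chemoselective catalytic hydrogenation; sulfide-poisoned palladium on carbon saturates the conjugated C=C but leaves the aryl ketone and the O-benzyl group.

Step 4
Reactants: 5 1-[4-(benzyloxy)phenyl]-3-[2-hydroxy-4,6-bis(methoxymethoxy)phenyl]propan-1-one
Product: 6 (1S)-1-[4-(benzyloxy)phenyl]-3-[2-hydroxy-4,6-bis(methoxymethoxy)phenyl]propan-1-ol
Conditions: RuCl[(S,S)-TsDPEN](p-cymene) (1 mol %), HCO2H/Et3N (5:2), CH2Cl2, 30 °C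
Reagents that add atoms: none
Why: Asymmetric transfer hydrogenation of an aryl alkyl ketone; the (S,S)-catalyst delivers hydride to the face that gives the (S)-carbinol, the sense established for acetophenone-type ketones, and the buffered medium should spare the MOM ethers.

Step 5
Reactants: 6 (1S)-1-[4-(benzyloxy)phenyl]-3-[2-hydroxy-4,6-bis(methoxymethoxy)phenyl]propan-1-ol
Product: 7 (2R)-2-[4-(benzyloxy)phenyl]-5,7-bis(methoxymethoxy)chromane
Conditions: PPh3, DIAD, toluene/THF, −20 to 0 °C
Reagents that add atoms: none
Why: Intramolecular Mitsunobu etherification; the phenol displaces the activated carbinol oxygen by SN2 (6-exo-tet) with inversion, so the (S)-alcohol gives the (2R)-flavan, and low temperature in a weakly polar medium is meant to suppress ionisation of the 4-alkoxybenzylic centre.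

Step 6
Reactants: 7 (2R)-2-[4-(benzyloxy)phenyl]-5,7-bis(methoxymethoxy)chromane
Product: 8 (2R)-2-[4-(benzyloxy)phenyl]-8-bromo-5,7-bis(methoxymethoxy)chromane
Conditions: NBS (1.0 equiv), CH2Cl2, −78 to 0 °C
Reagents that add atoms: N-bromosuccinimide, O=C1CCC(=O)N1Br
Why: Electrophilic aromatic bromination of the trioxygenated ring; C8 (between the ring oxygen and one alkoxy group) is more accessible than C6 (between two alkoxy groups), the preference known for 5,7-dialkoxyflavans.

Step 7
Reactants: 8 (2R)-2-[4-(benzyloxy)phenyl]-8-bromo-5,7-bis(methoxymethoxy)chromane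
Product: 10 (2R)-2-[4-(benzyloxy)phenyl]-5,7-bis(methoxymethoxy)chromane-8-carbaldehyde, via aryllithium 9 (not isolated)
Conditions: n-BuLi, THF, −78 °C; then DMF, −78 °C to rt; H2O
Reagents that add atoms: N,N-dimethylformamide, CN(C)C=O
Why: Bromine–lithium exchange is faster at −78 °C than any deprotonation and fixes the metal at C8; formylation of the aryllithium with DMF gives the aldehyde without touching C2.

Step 8
Reactants: 11 1-(2,4,6-trihydroxyphenyl)ethanone
Product: 12 1-[2,4-bis(benzyloxy)-6-hydroxyphenyl]ethanone
Conditions: BnBr (2.1 equiv), K2CO3, DMF, rt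
Reagents that add atoms: benzyl bromide, BrCc1ccccc1
Why: Williamson etherification of the two non-chelated hydroxyls; the hydroxyl hydrogen-bonded to the acetyl group is retained and is the one needed for pyranone closure.

Step 9
Reactants: 10 (2R)-2-[4-(benzyloxy)phenyl]-5,7-bis(methoxymethoxy)chromane-8-carbaldehyde; 12 1-[2,4-bis(benzyloxy)-6-hydroxyphenyl]ethanone
Product: 13 (E)-1-[2,4-bis(benzyloxy)-6-hydroxyphenyl]-3-[(2R)-2-[4-(benzyloxy)phenyl]-5,7-bis(methoxymethoxy)chroman-8-yl]prop-2-en-1-one
Conditions: KOH, EtOH/THF, rt to 40 °C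
Reagents that add atoms: none
Why: Claisen–Schmidt condensation, well known for 2,4,6-trialkoxybenzaldehydes with 2'-hydroxyacetophenones; the aldehyde cannot enolise and the 6'-alkoxy-2'-hydroxychalcone is expected to stay open as its phenoxide under base.

Step 10
Reactants: 13 (E)-1-[2,4-bis(benzyloxy)-6-hydroxyphenyl]-3-[(2R)-2-[4-(benzyloxy)phenyl]-5,7-bis(methoxymethoxy)chroman-8-yl]prop-2-en-1-one
Product: 15 5,7-bis(benzyloxy)-3-[(2R)-2-[4-(benzyloxy)phenyl]-5,7-dihydroxychroman-8-yl]-4H-chromen-4-one, via acetal 14 (not isolated)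
Conditions: PhI(OAc)2 (1.1 equiv), TsOH·H2O, MeOH/CH2Cl2, 0 °C to rt; then conc. HCl, 50 °C
Reagents that add atoms: none
Why: This is the oxidative rearrangement of a 2'-hydroxychalcone to an isoflavone by 1,2-aryl migration, a known reaction with trivalent iodine or Tl(NO3)3 in methanol. Acid-promoted addition of methanol to the enone gives a β-methoxy enol that is captured at the α-carbon by trivalent iodine. The flavan arene, a 2,4,6-trioxygenated and therefore excellent migrating group, shifts from the β- to the α-carbon through a phenonium ion as iodobenzene leaves, which makes C3–C8', and methanol traps the oxocarbenium ion as dimethyl acetal 14. On warming with acid the ring A hydroxyl attacks the methoxy-oxocarbenium ion from the acetal (6-exo-trig), which makes C2–O1 and closes the pyranone ring, and loss of methanol gives the chromone. The same acid then removes both MOM groups. No stereocentre is created, since the α-carbon of 14 becomes sp2, and C2' is not involved. Migration must outrun plain methoxylation and arene oxidation, which the electron-rich migrating ring, low temperature and a bare excess of oxidant (none left when the phenols appear) should secure. Closure must go through the ring A hydroxyl and not O7', which stays capped as its MOM ether until the chromone has formed.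

Step 11
Reactants: 15 5,7-bis(benzyloxy)-3-[(2R)-2-[4-(benzyloxy)phenyl]-5,7-dihydroxychroman-8-yl]-4H-chromen-4-one
Product: 16 5,7-bis(benzyloxy)-3-[(2R)-2-[4-(benzyloxy)phenyl]-5,7-bis(tert-butyldimethylsilyloxy)chroman-8-yl]-4H-chromen-4-one
Conditions: TBSCl, imidazole, DMF, rt to 40 °C
Reagents that add atoms: tert-butyldimethylsilyl chloride, CC(C)(C)[Si](C)(C)Cl
Why: Silylation of both phenols, so that no acidic OH consumes the amide base and no electron-rich phenoxide meets iodine in the next step; the silyl ethers later act as the fluoride trigger.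

Step 12
Reactants: 16 5,7-bis(benzyloxy)-3-[(2R)-2-[4-(benzyloxy)phenyl]-5,7-bis(tert-butyldimethylsilyloxy)chroman-8-yl]-4H-chromen-4-one
Product: 18 5,7-bis(benzyloxy)-3-[(2R)-2-[4-(benzyloxy)phenyl]-5,7-bis(tert-butyldimethylsilyloxy)chroman-8-yl]-2-iodo-4H-chromen-4-one, via zinc reagent 17 (not isolated)
Conditions: TMPZnCl·LiCl, THF, −30 to 0 °C; then I2, −30 °C
Reagents that add atoms: iodine, II
Why: Directed zincation of a chromone at C2, its most acidic C–H, by a hindered zinc amide that tolerates ethers and the carbonyl group, followed by iodinolysis of the C–Zn bond; this is known for chromones including 3-substituted ones.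

Step 13
Reactants: 18 5,7-bis(benzyloxy)-3-[(2R)-2-[4-(benzyloxy)phenyl]-5,7-bis(tert-butyldimethylsilyloxy)chroman-8-yl]-2-iodo-4H-chromen-4-one
Product: 21 coumaronochromone tetrabenzyl ether: 5,7,5'-tris(benzyloxy)-2'-[4-(benzyloxy)phenyl] (2'R)-flavan-fused benzofuro[2,3-b]chromen-4-one with C2=C3, O7' bonded to C2 and C8' to C3, via iodo diol 19 (not isolated), via phenol 20 (not isolated)
Conditions: Bu4NF, THF, 0 °C to rt; then BnBr, rt
Reagents that add atoms: benzyl bromide, BrCc1ccccc1
Why: Fluoride frees both phenoxides; the O7' phenoxide displaces iodide at C2 by addition–elimination on the vinylogous acyl iodide and closes the furan ring (the intramolecular form of the usual substitution of 2-halochromones by phenoxides), while the O5' phenoxide, which cannot reach C2, is benzylated in the same flask.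

Step 14
Reactants: 21 coumaronochromone tetrabenzyl ether; 22 [4-(benzyloxy)phenyl]boronic acid
Product: 23 (2S,3S,2'R)-5,7,5'-tris(benzyloxy)-2,2'-bis[4-(benzyloxy)phenyl] ketal (pentabenzyl ether of the target)
Conditions: Pd(OCOCF3)2 (10 mol %), (R)-t-BuPyOX (12 mol %), NH4PF6, H2O, ClCH2CH2Cl, 50 °C
Reagents that add atoms: none
Why: Proposed new method: a cationic arylpalladium species formed by transmetalation from 22 should insert the C2=C3 bond of 21 with the aryl group going to C2, the carbon made electrophilic by both the enone and its two oxygen substituents, and the C3-bound palladium enolate, which has no β-hydrogen and whose C2–O bonds are held away from a syn-coplanar arrangement by the fused rings, should be protonated by water; the closest known reaction type is the asymmetric conjugate addition of arylboronic acids to chromones and 2-substituted chromones catalysed by divalent palladium with pyridine-oxazoline ligands, which gives flavanones and tetrasubstituted chromanones; C2 is set by ligand-controlled facial selection in the insertion (the (R)-ligand is proposed by transposing the sense known for 3-substituted cyclic enones, with the (S)-ligand as the immediate alternative), and C3 follows because the five-membered ring permits only the cis ring fusion.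

Step 15
Reactants: 23 (2S,3S,2'R)-pentabenzyl ether of the target
Product: 24 target, (2S,3S,2'R)-5,7,5'-trihydroxy-2,2'-bis(4-hydroxyphenyl) ketal
Conditions: H2 (1 atm), Pd/C, EtOAc/MeOH, rt
Reagents that add atoms: none
Why: Hydrogenolysis of five primary O-benzyl ethers under neutral conditions; the tertiary benzylic ketal C–O bonds and the secondary C2'–O1' aryl ether are cleaved far more slowly, as debenzylations of flavans show, and no acid or base is present to open the ketal.

## Compound list

1 | 2,4,6-trihydroxybenzaldehyde | O=Cc1c(O)cc(O)cc1O | starting material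
2 | 2-hydroxy-4,6-bis(methoxymethoxy)benzaldehyde | O=Cc1c(O)cc(OCOC)cc1OCOC | intermediate
3 | 1-[4-(benzyloxy)phenyl]ethanone | CC(=O)c1ccc(OCc2ccccc2)cc1 | starting material
4 | (E)-1-[4-(benzyloxy)phenyl]-3-[2-hydroxy-4,6-bis(methoxymethoxy)phenyl]prop-2-en-1-one | O=C(/C=C/c1c(O)cc(OCOC)cc1OCOC)c1ccc(OCc2ccccc2)cc1 | intermediate
5 | 1-[4-(benzyloxy)phenyl]-3-[2-hydroxy-4,6-bis(methoxymethoxy)phenyl]propan-1-one | O=C(CCc1c(O)cc(OCOC)cc1OCOC)c1ccc(OCc2ccccc2)cc1 | intermediate
6 | (1S)-1-[4-(benzyloxy)phenyl]-3-[2-hydroxy-4,6-bis(methoxymethoxy)phenyl]propan-1-ol | O[C@@H](CCc1c(O)cc(OCOC)cc1OCOC)c1ccc(OCc2ccccc2)cc1 | intermediate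
7 | (2R)-2-[4-(benzyloxy)phenyl]-5,7-bis(methoxymethoxy)chromane | COCOc1cc(OCOC)c2c(c1)O[C@@H](c1ccc(OCc3ccccc3)cc1)CC2 | intermediate
8 | (2R)-2-[4-(benzyloxy)phenyl]-8-bromo-5,7-bis(methoxymethoxy)chromane | COCOc1cc(OCOC)c2c(c1Br)O[C@@H](c1ccc(OCc3ccccc3)cc1)CC2 | intermediate
9 | [(2R)-2-[4-(benzyloxy)phenyl]-5,7-bis(methoxymethoxy)chroman-8-yl]lithium | COCOc1cc(OCOC)c2c(c1[Li])O[C@@H](c1ccc(OCc3ccccc3)cc1)CC2 | intermediate
10 | (2R)-2-[4-(benzyloxy)phenyl]-5,7-bis(methoxymethoxy)chromane-8-carbaldehyde | COCOc1cc(OCOC)c2c(c1C=O)O[C@@H](c1ccc(OCc3ccccc3)cc1)CC2 | intermediate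
11 | 1-(2,4,6-trihydroxyphenyl)ethanone | CC(=O)c1c(O)cc(O)cc1O | starting material
12 | 1-[2,4-bis(benzyloxy)-6-hydroxyphenyl]ethanone | CC(=O)c1c(O)cc(OCc2ccccc2)cc1OCc1ccccc1 | intermediate
13 | (E)-1-[2,4-bis(benzyloxy)-6-hydroxyphenyl]-3-[(2R)-2-[4-(benzyloxy)phenyl]-5,7-bis(methoxymethoxy)chroman-8-yl]prop-2-en-1-one | O=C(/C=C/c1c(OCOC)cc(OCOC)c2c1O[C@@H](c1ccc(OCc3ccccc3)cc1)CC2)c1c(O)cc(OCc2ccccc2)cc1OCc1ccccc1 | intermediate
14 | 1-[2,4-bis(benzyloxy)-6-hydroxyphenyl]-2-[(2R)-2-[4-(benzyloxy)phenyl]-5,7-bis(methoxymethoxy)chroman-8-yl]-3,3-dimethoxypropan-1-one (both epimers at C2 of the propanone) | COC(OC)C(C(=O)c1c(O)cc(OCc2ccccc2)cc1OCc1ccccc1)c1c(OCOC)cc(OCOC)c2c1O[C@@H](c1ccc(OCc3ccccc3)cc1)CC2 | intermediate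
15 | 5,7-bis(benzyloxy)-3-[(2R)-2-[4-(benzyloxy)phenyl]-5,7-dihydroxychroman-8-yl]-4H-chromen-4-one | O=c1c(-c2c(O)cc(O)c3c2O[C@@H](c2ccc(OCc4ccccc4)cc2)CC3)coc2cc(OCc3ccccc3)cc(OCc3ccccc3)c12 | intermediate
16 | 5,7-bis(benzyloxy)-3-[(2R)-2-[4-(benzyloxy)phenyl]-5,7-bis(tert-butyldimethylsilyloxy)chroman-8-yl]-4H-chromen-4-one | O=c1c(-c2c(O[Si](C)(C)C(C)(C)C)cc(O[Si](C)(C)C(C)(C)C)c3c2O[C@@H](c2ccc(OCc4ccccc4)cc2)CC3)coc2cc(OCc3ccccc3)cc(OCc3ccccc3)c12 | intermediate
17 | chlorozinc derivative of 16 at C2 | O=c1c(-c2c(O[Si](C)(C)C(C)(C)C)cc(O[Si](C)(C)C(C)(C)C)c3c2O[C@@H](c2ccc(OCc4ccccc4)cc2)CC3)c([Zn]Cl)oc2cc(OCc3ccccc3)cc(OCc3ccccc3)c12 | intermediate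
18 | 5,7-bis(benzyloxy)-3-[(2R)-2-[4-(benzyloxy)phenyl]-5,7-bis(tert-butyldimethylsilyloxy)chroman-8-yl]-2-iodo-4H-chromen-4-one | O=c1c(-c2c(O[Si](C)(C)C(C)(C)C)cc(O[Si](C)(C)C(C)(C)C)c3c2O[C@@H](c2ccc(OCc4ccccc4)cc2)CC3)c(I)oc2cc(OCc3ccccc3)cc(OCc3ccccc3)c12 | intermediate
19 | 5,7-bis(benzyloxy)-3-[(2R)-2-[4-(benzyloxy)phenyl]-5,7-dihydroxychroman-8-yl]-2-iodo-4H-chromen-4-one (formed as its phenoxide) | O=c1c(-c2c(O)cc(O)c3c2O[C@@H](c2ccc(OCc4ccccc4)cc2)CC3)c(I)oc2cc(OCc3ccccc3)cc(OCc3ccccc3)c12 | intermediate
20 | 5'-hydroxy coumaronochromone: 5,7-bis(benzyloxy)-5'-hydroxy-2'-[4-(benzyloxy)phenyl] (2'R)-flavan-fused benzofuro[2,3-b]chromen-4-one (O7'–C2, C8'–C3, C2=C3) | O=c1c2c(OCc3ccccc3)cc(OCc3ccccc3)cc2oc2oc3cc(O)c4c(c3c12)O[C@@H](c1ccc(OCc2ccccc2)cc1)CC4 | intermediate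
21 | coumaronochromone tetrabenzyl ether: 5,7,5'-tris(benzyloxy)-2'-[4-(benzyloxy)phenyl] (2'R)-flavan-fused benzofuro[2,3-b]chromen-4-one (O7'–C2, C8'–C3, C2=C3) | O=c1c2c(OCc3ccccc3)cc(OCc3ccccc3)cc2oc2oc3cc(OCc5ccccc5)c4c(c3c12)O[C@@H](c1ccc(OCc2ccccc2)cc1)CC4 | intermediate
22 | [4-(benzyloxy)phenyl]boronic acid | OB(O)c1ccc(OCc2ccccc2)cc1 | starting material
23 | (2S,3S,2'R)-5,7,5'-tris(benzyloxy)-2,2'-bis[4-(benzyloxy)phenyl] ketal: chroman-4-one with C2 bonded to O7' and C3 bonded to C8' of the flavan | O=C1c2c(OCc3ccccc3)cc(OCc3ccccc3)cc2O[C@@]2(c3ccc(OCc5ccccc5)cc3)Oc3cc(OCc5ccccc5)c4c(c3[C@@H]12)O[C@@H](c1ccc(OCc2ccccc2)cc1)CC4 | intermediate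
24 | target: (2S,3S,2'R)-5,7,5'-trihydroxy-2,2'-bis(4-hydroxyphenyl) ketal, chroman-4-one with C2 bonded to O7' and C3 bonded to C8' of the flavan | O=C1c2c(O)cc(O)cc2O[C@@]2(c3ccc(O)cc3)Oc3cc(O)c4c(c3[C@@H]12)O[C@@H](c1ccc(O)cc1)CC4 | target

## Step count and least certain steps

Total: 15 steps. Longest linear sequence: 14 steps (steps 1–7 and 9–15); step 8 is the one-step side branch.

**Step 14 (proposed new method).** Most likely failures: migratory insertion into a tetrasubstituted, donor-substituted alkene that is part of a furan may be too slow, so that protodeboronation and homocoupling of 22 consume the reagent; facial selection on a flat substrate may be poor; and the product ketal may ionise at C2 in the weakly acidic medium and open. Fallback with known reaction types, giving up catalyst control: setting out from 21, a chlorosilane-accelerated, copper-mediated conjugate addition of commercial 4-(benzyloxy)phenylmagnesium bromide (CuBr·SMe2, Me3SiCl, THF, −78 °C), the usual way to add Grignard reagents to chromones, would give trimethylsilyl enol ether F1 as both C2 epimers, the enolate being trapped before it can eliminate an aryloxide. Buffered desilylation (Bu4NF/AcOH, −78 °C) protonates C3 on the only accessible face and would give 23 together with its (2R,3R,2'R) diastereomer F2. The two are diastereomers because of C2' and would be separated by chromatography, rejoining the route at 23.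

**Step 10 (key step).** Most likely failures: capture of the oxocarbenium ion by the O7' oxygen (with loss of the MOM group) in place of the ring A hydroxyl, leading to a dihydrobenzofuran and on to a 3-aroylbenzofuran; oxidation of the electron-rich arene or of phenols freed too early; acid-induced opening at C2' during the finish. Fallback that forms C3–C8' by cross-coupling: setting out from bromide 8, lithiation and trapping with 2-isopropoxy-4,4,5,5-tetramethyl-1,3,2-dioxaborolane would give boronic ester F3. Ketone 12 would be converted with DMF dimethyl acetal into enaminone F4 and then with iodine into 3-iodochromone F5. Suzuki–Miyaura coupling of F3 with F5 (Pd(OAc)2/SPhos, K3PO4, toluene/H2O) would give bis-MOM isoflavone F6, and HCl in methanol would remove the MOM groups to rejoin the route at 15.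

**Step 5.** Most likely failure: ionisation of the activated 4-alkoxybenzylic oxyphosphonium intermediate in competition with SN2 closure, eroding the enantiomeric purity at C2'. Fallback that avoids substitution at the benzylic carbon: setting out from ketone 5, acid-catalysed cyclodehydration (PPTS, toluene, reflux, water removal) would give 4H-chromene F7. Asymmetric hydrogenation of this cyclic enol ether with a cationic iridium phosphine-oxazoline complex, [Ir(cod)(L)][B(3,5-(CF3)2C6H3)4], a known route to 2-arylchromanes, would give 7 directly; the ligand enantiomer is chosen for (2R).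

**Step 6.** Most likely failure: competing bromination at C6' or dibromination, since MOM groups shield C6' less than benzyl groups do. Fallback that fixes the regiochemistry through the phenol: setting out from 6, magnesium-mediated ortho-formylation (MgCl2, Et3N, paraformaldehyde, MeCN, reflux) can only attack the one free position ortho to the free hydroxyl, the future C8', and would give salicylaldehyde F8. Mitsunobu closure of F8 as in step 5 would give 10 directly, rejoining the route one step later.

**Step 15.** Most likely failure: hydrogenolysis of the benzylic C2–O bonds of the ketal or of C2'–O1', or ring-opening of the ketal on the catalyst surface. Fallback that removes hydrogen from the last step: setting out from 21, hydrogenolysis at the robust coumaronochromone stage would give tetraol F9; silylation (TBSCl, imidazole) of the three unchelated phenols would give tris-silyl ether F10; the arylation of step 14 with commercial 4-(tert-butyldimethylsilyloxy)phenylboronic acid would give tetrakis-silyl ketal F11; buffered fluoride (HF·pyridine/pyridine, THF, 0 °C) would then give 24.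

## Further compounds

F1 | step 14 | trimethylsilyl enol ether of 23 (C4–OSiMe3, C3=C4; both C2 epimers, 2'R) | C[Si](C)(C)OC1=C2c3c(OC2(c2ccc(OCc4ccccc4)cc2)Oc2cc(OCc4ccccc4)cc(OCc4ccccc4)c12)cc(OCc1ccccc1)c1c3O[C@@H](c2ccc(OCc3ccccc3)cc2)CC1
F2 | step 14 | (2R,3R,2'R) diastereomer of 23 | O=C1c2c(OCc3ccccc3)cc(OCc3ccccc3)cc2O[C@]2(c3ccc(OCc5ccccc5)cc3)Oc3cc(OCc5ccccc5)c4c(c3[C@H]12)O[C@@H](c1ccc(OCc2ccccc2)cc1)CC4
F3 | step 10 | 2-[(2R)-2-[4-(benzyloxy)phenyl]-5,7-bis(methoxymethoxy)chroman-8-yl]-4,4,5,5-tetramethyl-1,3,2-dioxaborolane | CC1(C)OB(OC1(C)C)c1c(OCOC)cc(OCOC)c2c1O[C@@H](c1ccc(OCc3ccccc3)cc1)CC2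
F4 | step 10 | (E)-1-[2,4-bis(benzyloxy)-6-hydroxyphenyl]-3-(dimethylamino)prop-2-en-1-one | CN(C)/C=C/C(=O)c1c(O)cc(OCc2ccccc2)cc1OCc1ccccc1
F5 | step 10 | 5,7-bis(benzyloxy)-3-iodo-4H-chromen-4-one | O=c1c(I)coc2cc(OCc3ccccc3)cc(OCc3ccccc3)c12
F6 | step 10 | 5,7-bis(benzyloxy)-3-[(2R)-2-[4-(benzyloxy)phenyl]-5,7-bis(methoxymethoxy)chroman-8-yl]-4H-chromen-4-one | O=c1c(-c2c(OCOC)cc(OCOC)c3c2O[C@@H](c2ccc(OCc4ccccc4)cc2)CC3)coc2cc(OCc3ccccc3)cc(OCc3ccccc3)c12
F7 | step 5 | 2-[4-(benzyloxy)phenyl]-5,7-bis(methoxymethoxy)-4H-chromene | COCOc1cc(OCOC)c2c(c1)OC(c1ccc(OCc3ccccc3)cc1)=CC2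
F8 | step 6 | 3-[(3S)-3-[4-(benzyloxy)phenyl]-3-hydroxypropyl]-2-hydroxy-4,6-bis(methoxymethoxy)benzaldehyde | O=Cc1c(O)c(CC[C@H](O)c2ccc(OCc3ccccc3)cc2)c(OCOC)cc1OCOC
F9 | step 15 | 5,7,5'-trihydroxy-2'-(4-hydroxyphenyl) (2'R)-flavan-fused benzofuro[2,3-b]chromen-4-one (debenzylated 21) | O=c1c2c(O)cc(O)cc2oc2oc3cc(O)c4c(c3c12)O[C@@H](c1ccc(O)cc1)CC4
F10 | step 15 | 7,5',4'''-tris(tert-butyldimethylsilyl) ether of F9 (5-OH free) | O=c1c2c(O)cc(O[Si](C)(C)C(C)(C)C)cc2oc2oc3cc(O[Si](C)(C)C(C)(C)C)c4c(c3c12)O[C@@H](c1ccc(O[Si](C)(C)C(C)(C)C)cc1)CC4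
F11 | step 15 | (2S,3S,2'R)-7,5',4'',4'''-tetrakis(tert-butyldimethylsilyl) ether of 24 (5-OH free) | O=C1c2c(O)cc(O[Si](C)(C)C(C)(C)C)cc2O[C@@]2(c3ccc(O[Si](C)(C)C(C)(C)C)cc3)Oc3cc(O[Si](C)(C)C(C)(C)C)c4c(c3[C@@H]12)O[C@@H](c1ccc(O[Si](C)(C)C(C)(C)C)cc1)CC4
A1 | alternative 1 | {2-[4-(benzyloxy)phenyl]-5-[(3S)-3-[4-(benzyloxy)phenyl]-3-(triethylsilyloxy)propyl]-4-hydroxy-6-(triisopropylsilyloxy)benzofuran-3-yl}[2,4,6-tris(benzyloxy)phenyl]methanone | O=C(c1c(OCc2ccccc2)cc(OCc2ccccc2)cc1OCc1ccccc1)c1c(-c2ccc(OCc3ccccc3)cc2)oc2cc(O[Si](C(C)C)(C(C)C)C(C)C)c(CC[C@H](O[Si](CC)(CC)CC)c3ccc(OCc4ccccc4)cc3)c(O)c12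
A2 | alternative 1 | 2-diazo-1-{5-[4-(benzyloxy)phenyl]-4-[2,4,6-tris(benzyloxy)benzoyl]furan-2-yl}ethanone | [N-]=[N+]=CC(=O)c1cc(C(=O)c2c(OCc3ccccc3)cc(OCc3ccccc3)cc2OCc2ccccc2)c(-c2ccc(OCc3ccccc3)cc2)o1
A3 | alternative 1 | (S)-{[1-[4-(benzyloxy)phenyl]-5-(triisopropylsilyloxy)pent-4-yn-1-yl]oxy}triethylsilane | CC(C)[Si](OC#CCC[C@H](O[Si](CC)(CC)CC)c1ccc(OCc2ccccc2)cc1)(C(C)C)C(C)C
A4 | alternative 2 | hexabenzyl 3-aroyl-2-arylbenzofuran fused to the (R)-flavan | O=C(c1c(OCc2ccccc2)cc(OCc2ccccc2)cc1OCc1ccccc1)c1c(-c2ccc(OCc3ccccc3)cc2)oc2cc(OCc3ccccc3)c3c(c12)O[C@@H](c1ccc(OCc2ccccc2)cc1)CC3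
A5 | alternative 2 | (2R)-5-(benzyloxy)-2-[4-(benzyloxy)phenyl]-8-{[4-(benzyloxy)phenyl]ethynyl}chroman-7-ol | Oc1cc(OCc2ccccc2)c2c(c1C#Cc1ccc(OCc3ccccc3)cc1)O[C@@H](c1ccc(OCc3ccccc3)cc1)CC2
A6 | alternative 2 | 1,3,5-tris(benzyloxy)-2-iodobenzene | Ic1c(OCc2ccccc2)cc(OCc2ccccc2)cc1OCc1ccccc1
A7 | alternative 2 | carbon monoxide | [C-]#[O+]
A8 | alternative 3 | (2S,3S,2'R)-tetrabenzyl ether of the target with free 4'''-hydroxyl | O=C1c2c(OCc3ccccc3)cc(OCc3ccccc3)cc2O[C@@]2(c3ccc(OCc5ccccc5)cc3)Oc3cc(OCc5ccccc5)c4c(c3[C@@H]12)O[C@@H](c1ccc(O)cc1)CC4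
A9 | alternative 3 | ketal core carrying C8a' hydroxyl and C4a' hydroxymethyl (ortho-hydroxybenzyl alcohol), 5,7,5',4''-tetrabenzyl ether | O=C1c2c(OCc3ccccc3)cc(OCc3ccccc3)cc2O[C@@]2(c3ccc(OCc5ccccc5)cc3)Oc3cc(OCc5ccccc5)c(CO)c(O)c3[C@@H]12
A10 | alternative 3 | 4-vinylphenol | C=Cc1ccc(O)cc1
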